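The dihydrofuran ring B (O1, C2, C3, C3a, C7a) is disconnected at O1–C2. The key step exploits that C2 is benzylic to the C2 aryl (ring C), whose para oxygen O4′ can push out the C2 hydroxyl to give a para-quinone methide, while the C7a phenol oxygen of ring A is placed for five-membered closure. One chiral-acid-catalysed operation closes ring B, forms O1–C2 and sets C2, to which C3 adjusts trans. The precursor is a racemic aldol adduct, a methyl 2,3-diaryl-3-hydroxypropanoate with the ring A ortho phenol and ring C para phenol free and O7 and O3′ benzylated. The lactate acrylate arm is added later by C4–H olefination.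

Key step: step 7

Remarks on the chemistry (benzofuran numbering for the core, primed numbers for ring C):
- The chiral acid is used as the antipode favouring attack on the C2 face that gives (2S); the sense cannot be predicted for this untested closure, and one calibration run would settle the choice.
- Assumption: 3-(benzyloxy)-4-hydroxybenzaldehyde 5 and (R)-3-(3,4-dihydroxyphenyl)lactic acid 14 are taken as purchasable.
- Free glyoxylic acid hydroxyalkylates a 2-alkoxyphenol para to the hydroxyl, so it cannot place the acetic ester arm ortho to the future O1. Ring A is therefore built by ortho bromination and zinc enolate coupling.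
- The base equilibration of C3 is placed after O4′ is benzylated, because alkoxide acting on the free para phenol could reopen O1–C2 through the phenoxide and erode C2.

**Route**

Step 1
Reactants: 1 2-(benzyloxy)phenol
Product: 2 2-(benzyloxy)-6-bromophenol
Conditions: NBS, i-Pr2NH (cat.), CH2Cl2, 0 °C → rt
Reagents that add atoms: N-bromosuccinimide, O=C1CCC(=O)N1Br
Why: Amine-mediated ortho bromination of a phenol, in which the hydrogen-bonded bromine donor is delivered next to the hydroxyl, so the only free ortho position (C6) should be substituted in preference to the para position.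

Step 2
Reactants: 2 2-(benzyloxy)-6-bromophenol
Product: 3 [2-(benzyloxy)-6-bromophenoxy](tert-butyl)dimethylsilane
Conditions: TBSCl, imidazole, DMF, rt
Reagents that add atoms: tert-butyl(chloro)dimethylsilane, CC(C)(C)[Si](C)(C)Cl
Why: Imidazole-promoted O-silylation of a phenol masks the acidic hydroxyl before the organozinc coupling and the enolate chemistry.

Step 3
Reactants: 3 [2-(benzyloxy)-6-bromophenoxy](tert-butyl)dimethylsilane
Product: 4 methyl 2-[3-(benzyloxy)-2-{[tert-butyl(dimethyl)silyl]oxy}phenyl]acetate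
Conditions: BrZnCH2CO2Me (from methyl bromoacetate, Zn dust, THF), Pd2(dba)3 (cat.), XPhos, THF, 60 °C
Reagents that add atoms: methyl bromoacetate, COC(=O)CBr (used as its zinc reagent bromo(2-methoxy-2-oxoethyl)zinc, COC(=O)C[Zn]Br)
Why: Negishi-type coupling of a Reformatsky reagent with an aryl bromide under zerovalent palladium and a bulky biaryl phosphine, whose neutral zinc enolate should tolerate the silyl and benzyl ethers.

Step 4
Reactants: 5 3-(benzyloxy)-4-hydroxybenzaldehyde
Product: 6 3-(benzyloxy)-4-{[tert-butyl(dimethyl)silyl]oxy}benzaldehyde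
Conditions: TBSCl, imidazole, CH2Cl2, rt
Reagents that add atoms: tert-butyl(chloro)dimethylsilane, CC(C)(C)[Si](C)(C)Cl
Why: O-silylation of the phenol removes the phenoxide that would otherwise deactivate the aldehyde towards the enolate.

Step 5
Reactants: 4 methyl 2-[3-(benzyloxy)-2-{[tert-butyl(dimethyl)silyl]oxy}phenyl]acetate; 6 3-(benzyloxy)-4-{[tert-butyl(dimethyl)silyl]oxy}benzaldehyde
Product: 8 methyl 2-[3-(benzyloxy)-2-{[tert-butyl(dimethyl)silyl]oxy}phenyl]-3-[3-(benzyloxy)-4-{[tert-butyl(dimethyl)silyl]oxy}phenyl]-3-hydroxypropanoate (racemic syn/anti mixture), via lithium enolate 7 (not isolated)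
Conditions: LiN(i-Pr)2, THF, −78 °C; then 6, −78 °C; aq NH4Cl
Reagents that add atoms: none
Why: Directed aldol addition of a preformed lithium ester enolate to a non-enolisable aldehyde forms the future C2–C3 bond; both new centres are deliberately left uncontrolled because the carbinol centre is flattened in step 7 and C3 is equilibrated in step 9.

Step 6
Reactants: 8 the bis-silylated aldol adduct
Product: 9 methyl 2-[3-(benzyloxy)-2-hydroxyphenyl]-3-[3-(benzyloxy)-4-hydroxyphenyl]-3-hydroxypropanoate (racemic syn/anti mixture)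
Conditions: TBAF, AcOH, THF, 0 °C
Reagents that add atoms: none
Why: Fluoride cleavage of the two aryl silyl ethers, buffered with acetic acid so that free phenoxide cannot trigger retro-aldol cleavage or premature quinone methide formation.

Step 7
Reactants: 9 methyl 2-[3-(benzyloxy)-2-hydroxyphenyl]-3-[3-(benzyloxy)-4-hydroxyphenyl]-3-hydroxypropanoate
Product: 11 methyl (2S,3S)-7-(benzyloxy)-2-[3-(benzyloxy)-4-hydroxyphenyl]-2,3-dihydro-1-benzofuran-3-carboxylate, via para-quinone methide 10 (not isolated)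
Conditions: 3,3′-bis(2,4,6-triisopropylphenyl)-1,1′-binaphthyl-2,2′-diyl hydrogen phosphate (10 mol %; the antipode that gives (2S,3S)-11), 4 Å MS, toluene (0.01 M), 0 °C → rt
Reagents that add atoms: none
Why: Proposed new method: the acid should activate the C2 carbinol while binding the para phenol, so that loss of water leaves para-quinone methide 10 paired with the chiral phosphate; the phenol oxygen on C7a then attacks the methide carbon and ring C rearomatises. The nearest established chemistry is the phosphoric-acid-catalysed 1,6-addition of nucleophiles to para-quinone methides released in situ from para-hydroxybenzylic alcohols, together with the non-asymmetric quinone methide ring closure used for dihydrobenzofuran neolignans; an intramolecular enantioselective oxygen closure next to an ester has not been demonstrated. Ring B closes in a 5-exo-trig mode, the exocyclic methide C=C lying outside the new five-membered ring. C2 is controlled by the phosphate, which must shield one face of the planar methide after the carbinol configuration of 9 has been erased; C3 is controlled by the preference of the ester and the C2 aryl for opposite ring faces, reached directly where the methide equilibrates C3 through its para-hydroxystilbene tautomer before closing, and otherwise by the base equilibration in step 9. The step needs oxygen closure to outrun both that tautomerisation as a dead end and intermolecular C-alkylation; the ortho placement of the phenol five atoms from C2 (no carbon of ring A can reach C2), high dilution and sieves should secure this.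

Step 8
Reactants: 11 methyl (2S,3S)-7-(benzyloxy)-2-[3-(benzyloxy)-4-hydroxyphenyl]-2,3-dihydro-1-benzofuran-3-carboxylate
Product: 12 methyl (2S,3S)-7-(benzyloxy)-2-[3,4-bis(benzyloxy)phenyl]-2,3-dihydro-1-benzofuran-3-carboxylate
Conditions: BnBr, K2CO3, acetone, rt
Reagents that add atoms: benzyl bromide, BrCc1ccccc1
Why: Williamson etherification of the para phenol, which removes the quinone methide pathway so that C2 can no longer ionise in the basic and oxidative steps that follow.

Step 9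
Reactants: 12 methyl (2S,3S)-7-(benzyloxy)-2-[3,4-bis(benzyloxy)phenyl]-2,3-dihydro-1-benzofuran-3-carboxylate
Product: 13 (2S,3S)-7-(benzyloxy)-2-[3,4-bis(benzyloxy)phenyl]-2,3-dihydro-1-benzofuran-3-carboxylic acid
Conditions: NaOMe (cat.), MeOH/THF, rt; then aq NaOH, 40 °C; then 1 M HCl
Reagents that add atoms: sodium hydroxide, [Na+].[OH-]
Why: Enolate equilibration at C3 followed by saponification, in which any C3-epimeric (cis) ester should relax to the trans ester under thermodynamic control from the fixed C2 centre before hydroxide cleaves the ester, ring opening by β-elimination being the disfavoured reverse of a 5-endo-trig closure.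

Step 10
Reactants: 14 (2R)-3-(3,4-dihydroxyphenyl)-2-hydroxypropanoic acid
Product: 15 methyl (2R)-3-(3,4-dihydroxyphenyl)-2-hydroxypropanoate
Conditions: MeOH, H2SO4 (cat.), reflux
Reagents that add atoms: methanol, CO
Why: Fischer esterification, which does not involve the stereocentre taken from the chiral pool.

Step 11
Reactants: 15 methyl (2R)-3-(3,4-dihydroxyphenyl)-2-hydroxypropanoate
Product: 16 methyl (2R)-3-[3,4-bis(benzyloxy)phenyl]-2-hydroxypropanoate
Conditions: BnBr, K2CO3, DMF, rt, N2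
Reagents that add atoms: benzyl bromide, BrCc1ccccc1
Why: Williamson etherification in which carbonate deprotonates only the two phenols, so the secondary alcohol should stay free.

Step 12
Reactants: 16 methyl (2R)-3-[3,4-bis(benzyloxy)phenyl]-2-hydroxypropanoate
Product: 17 methyl (2R)-2-(acryloyloxy)-3-[3,4-bis(benzyloxy)phenyl]propanoate
Conditions: acryloyl chloride, Et3N, CH2Cl2, 0 °C
Reagents that add atoms: acryloyl chloride, C=CC(=O)Cl
Why: O-acylation of the secondary alcohol with an acid chloride, with retention at the carbinol carbon because its C–O bond is not broken.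

Step 13
Reactants: 13 (2S,3S)-7-(benzyloxy)-2-[3,4-bis(benzyloxy)phenyl]-2,3-dihydro-1-benzofuran-3-carboxylic acid; 17 methyl (2R)-2-(acryloyloxy)-3-[3,4-bis(benzyloxy)phenyl]propanoate
Product: 18 (2S,3S)-7-(benzyloxy)-2-[3,4-bis(benzyloxy)phenyl]-4-[(1E)-3-{[(2R)-3-[3,4-bis(benzyloxy)phenyl]-1-methoxy-1-oxopropan-2-yl]oxy}-3-oxoprop-1-en-1-yl]-2,3-dihydro-1-benzofuran-3-carboxylic acid
Conditions: Pd(OAc)2 (cat.), N-acetyl-L-isoleucine (cat.), KHCO3, O2 (1 atm), t-AmOH, 85 °C
Reagents that add atoms: none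
Why: Carboxylate-directed ortho C–H olefination of an arylacetic acid by divalent palladium with an N-acetyl amino acid ligand (Fujiwara–Moritani type), in which the C3 carboxylate guides palladation to C4, the only free position ortho to C3a, and syn insertion with β-hydride elimination gives the E cinnamate while O2 reoxidises the metal.

Step 14
Reactants: 18 the penta-O-benzyl acid
Product: 19 (2S,3S)-4-[(1E)-3-{[(2R)-3-(3,4-dihydroxyphenyl)-1-methoxy-1-oxopropan-2-yl]oxy}-3-oxoprop-1-en-1-yl]-2-(3,4-dihydroxyphenyl)-7-hydroxy-2,3-dihydro-1-benzofuran-3-carboxylic acid (the target)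
Conditions: BCl3, C6Me5H, CH2Cl2, −78 °C; aq work-up
Reagents that add atoms: none
Why: Lewis acid debenzylation of aryl benzyl ethers with pentamethylbenzene as a non-basic benzyl cation scavenger, under which the alkene, both esters, the acid and the three stereocentres are expected to survive at −78 °C.

**Compound list**

1 | 2-(benzyloxy)phenol | Oc1ccccc1OCc1ccccc1 | starting material
2 | 2-(benzyloxy)-6-bromophenol | Oc1c(Br)cccc1OCc1ccccc1 | intermediate
3 | [2-(benzyloxy)-6-bromophenoxy](tert-butyl)dimethylsilane | CC(C)(C)[Si](C)(C)Oc1c(Br)cccc1OCc1ccccc1 | intermediate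
4 | methyl 2-[3-(benzyloxy)-2-{[tert-butyl(dimethyl)silyl]oxy}phenyl]acetate | COC(=O)Cc1cccc(OCc2ccccc2)c1O[Si](C)(C)C(C)(C)C | intermediate
5 | 3-(benzyloxy)-4-hydroxybenzaldehyde | O=Cc1ccc(O)c(OCc2ccccc2)c1 | starting material
6 | 3-(benzyloxy)-4-{[tert-butyl(dimethyl)silyl]oxy}benzaldehyde | O=Cc1ccc(O[Si](C)(C)C(C)(C)C)c(OCc2ccccc2)c1 | intermediate
7 | lithium 2-[3-(benzyloxy)-2-{[tert-butyl(dimethyl)silyl]oxy}phenyl]-1-methoxyethen-1-olate | [Li+].COC([O-])=Cc1cccc(OCc2ccccc2)c1O[Si](C)(C)C(C)(C)C | intermediate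
8 | methyl 2-[3-(benzyloxy)-2-{[tert-butyl(dimethyl)silyl]oxy}phenyl]-3-[3-(benzyloxy)-4-{[tert-butyl(dimethyl)silyl]oxy}phenyl]-3-hydroxypropanoate (racemic, syn/anti mixture) | COC(=O)C(c1cccc(OCc2ccccc2)c1O[Si](C)(C)C(C)(C)C)C(O)c1ccc(O[Si](C)(C)C(C)(C)C)c(OCc2ccccc2)c1 | intermediate
9 | methyl 2-[3-(benzyloxy)-2-hydroxyphenyl]-3-[3-(benzyloxy)-4-hydroxyphenyl]-3-hydroxypropanoate (racemic, syn/anti mixture) | COC(=O)C(c1cccc(OCc2ccccc2)c1O)C(O)c1ccc(O)c(OCc2ccccc2)c1 | intermediate
10 | methyl 2-[3-(benzyloxy)-2-hydroxyphenyl]-3-[3-(benzyloxy)-4-oxocyclohexa-2,5-dien-1-ylidene]propanoate | COC(=O)C(c1cccc(OCc2ccccc2)c1O)C=C1C=CC(=O)C(OCc2ccccc2)=C1 | intermediate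
11 | methyl (2S,3S)-7-(benzyloxy)-2-[3-(benzyloxy)-4-hydroxyphenyl]-2,3-dihydro-1-benzofuran-3-carboxylate | c1ccc(OCc3ccccc3)c2c1[C@H](C(=O)OC)[C@@H](c1ccc(O)c(OCc3ccccc3)c1)O2 | intermediate
12 | methyl (2S,3S)-7-(benzyloxy)-2-[3,4-bis(benzyloxy)phenyl]-2,3-dihydro-1-benzofuran-3-carboxylate | c1ccc(OCc3ccccc3)c2c1[C@H](C(=O)OC)[C@@H](c1ccc(OCc3ccccc3)c(OCc3ccccc3)c1)O2 | intermediate
13 | (2S,3S)-7-(benzyloxy)-2-[3,4-bis(benzyloxy)phenyl]-2,3-dihydro-1-benzofuran-3-carboxylic acid | c1ccc(OCc3ccccc3)c2c1[C@H](C(=O)O)[C@@H](c1ccc(OCc3ccccc3)c(OCc3ccccc3)c1)O2 | intermediate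
14 | (2R)-3-(3,4-dihydroxyphenyl)-2-hydroxypropanoic acid | OC(=O)[C@@H](Cc1ccc(O)c(O)c1)O | starting material
15 | methyl (2R)-3-(3,4-dihydroxyphenyl)-2-hydroxypropanoate | COC(=O)[C@@H](Cc1ccc(O)c(O)c1)O | intermediate
16 | methyl (2R)-3-[3,4-bis(benzyloxy)phenyl]-2-hydroxypropanoate | COC(=O)[C@@H](Cc1ccc(OCc2ccccc2)c(OCc2ccccc2)c1)O | intermediate
17 | methyl (2R)-2-(acryloyloxy)-3-[3,4-bis(benzyloxy)phenyl]propanoate | COC(=O)[C@@H](Cc1ccc(OCc2ccccc2)c(OCc2ccccc2)c1)OC(=O)C=C | intermediate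
18 | (2S,3S)-7-(benzyloxy)-2-[3,4-bis(benzyloxy)phenyl]-4-[(1E)-3-{[(2R)-3-[3,4-bis(benzyloxy)phenyl]-1-methoxy-1-oxopropan-2-yl]oxy}-3-oxoprop-1-en-1-yl]-2,3-dihydro-1-benzofuran-3-carboxylic acid | COC(=O)[C@@H](Cc1ccc(OCc2ccccc2)c(OCc2ccccc2)c1)OC(=O)/C=C/c1ccc(OCc2ccccc2)c2c1[C@H](C(=O)O)[C@@H](c1ccc(OCc3ccccc3)c(OCc3ccccc3)c1)O2 | intermediate
19 | (2S,3S)-4-[(1E)-3-{[(2R)-3-(3,4-dihydroxyphenyl)-1-methoxy-1-oxopropan-2-yl]oxy}-3-oxoprop-1-en-1-yl]-2-(3,4-dihydroxyphenyl)-7-hydroxy-2,3-dihydro-1-benzofuran-3-carboxylic acid | COC(=O)[C@@H](Cc1ccc(O)c(O)c1)OC(=O)/C=C/c1ccc(O)c2c1[C@H](C(=O)O)[C@@H](c1ccc(O)c(O)c1)O2 | target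

**Step count**

Total: 14 steps. Longest linear sequence: 10 steps (steps 1, 2, 3, 5, 6, 7, 8, 9, 13, 14).

**Steps most likely to fail**

1. Step 7 (the proposed method). Possible failures are weak facial control at the methide carbon, tautomerisation of the methide to the para-hydroxystilbene outrunning ring closure, and re-ionisation of the product eroding C2. The fallback uses known chemistry, sets out from 4 and returns at 13. The silyl ether of 4 would be cleaved (TBAF, AcOH, THF) to methyl 2-[3-(benzyloxy)-2-hydroxyphenyl]acetate F1. The phenol would be alkylated with 3,4-bis(benzyloxy)benzyl chloride (K2CO3, DMF) to methyl 2-[3-(benzyloxy)-2-{[3,4-bis(benzyloxy)phenyl]methoxy}phenyl]acetate F2. Diazo transfer (4-acetamidobenzenesulfonyl azide, DBU, MeCN) would give methyl 2-[3-(benzyloxy)-2-{[3,4-bis(benzyloxy)phenyl]methoxy}phenyl]-2-diazoacetate F3. Enantioselective intramolecular carbenoid C–H insertion into the ether methylene would then form C2–C3 instead of O1–C2. It would be catalysed by the antipode of Rh2(PTTL)4, dirhodium tetrakis(N-phthaloyl-tert-leucinate), that delivers (2S), in toluene at low temperature. The expected product is the cis ester methyl (2S,3R)-7-(benzyloxy)-2-[3,4-bis(benzyloxy)phenyl]-2,3-dihydro-1-benzofuran-3-carboxylate F4. The conditions of step 9 would then epimerise C3 to trans and saponify, which leads to 13.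

2. Step 13. Possible failures are slow insertion or breakdown of the elaborate α-acyloxy ester acrylate under the hot, basic, oxidative conditions (elimination or acyl cleavage), and competing palladation on ring C. The fallback sets out from 13 and returns at 19. Acid 13 would be olefinated under the same type of conditions with the robust tert-butyl acrylate to give (2S,3S)-7-(benzyloxy)-2-[3,4-bis(benzyloxy)phenyl]-4-[(1E)-3-tert-butoxy-3-oxoprop-1-en-1-yl]-2,3-dihydro-1-benzofuran-3-carboxylic acid F5. The C3 acid would be capped (BnBr, K2CO3, DMF) as benzyl (2S,3S)-7-(benzyloxy)-2-[3,4-bis(benzyloxy)phenyl]-4-[(1E)-3-tert-butoxy-3-oxoprop-1-en-1-yl]-2,3-dihydro-1-benzofuran-3-carboxylate F6. The tert-butyl ester would be cleaved (TFA, CH2Cl2, 0 °C) to (2E)-3-[(2S,3S)-7-(benzyloxy)-3-[(benzyloxy)carbonyl]-2-[3,4-bis(benzyloxy)phenyl]-2,3-dihydro-1-benzofuran-4-yl]prop-2-enoic acid F7. Steglich esterification with alcohol 16 (EDC, DMAP, CH2Cl2) would give benzyl (2S,3S)-7-(benzyloxy)-2-[3,4-bis(benzyloxy)phenyl]-4-[(1E)-3-{[(2R)-3-[3,4-bis(benzyloxy)phenyl]-1-methoxy-1-oxopropan-2-yl]oxy}-3-oxoprop-1-en-1-yl]-2,3-dihydro-1-benzofuran-3-carboxylate F8. The conditions of step 14 would remove the benzyl ester together with the five ethers and give 19.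

3. Step 14. Possible failures are Lewis acid ionisation of the benzylic O1–C2 ether (ring opening, scrambling of C2 or capture by the scavenger) and incomplete cleavage of five ethers. The fallback moves to a fluoride-labile end game, sets out from 13 and 15 and returns at 19.
   - Hydrogenolysis of 13 (H2, Pd/C, EtOAc, rt), possible because no alkene is present yet, would give (2S,3S)-2-(3,4-dihydroxyphenyl)-7-hydroxy-2,3-dihydro-1-benzofuran-3-carboxylic acid F9.
   - Silylation (TIPSCl, imidazole, DMF) would give triisopropylsilyl (2S,3S)-2-{3,4-bis[(triisopropylsilyl)oxy]phenyl}-7-[(triisopropylsilyl)oxy]-2,3-dihydro-1-benzofuran-3-carboxylate F10.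
   - The labile silyl ester would be hydrolysed (AcOH, THF, H2O) to (2S,3S)-2-{3,4-bis[(triisopropylsilyl)oxy]phenyl}-7-[(triisopropylsilyl)oxy]-2,3-dihydro-1-benzofuran-3-carboxylic acid F11.
   - In parallel, 15 would be silylated on the catechol (TIPSCl, imidazole, DMF) to methyl (2R)-3-{3,4-bis[(triisopropylsilyl)oxy]phenyl}-2-hydroxypropanoate F12 and acylated (acryloyl chloride, Et3N) to methyl (2R)-2-(acryloyloxy)-3-{3,4-bis[(triisopropylsilyl)oxy]phenyl}propanoate F13.
   - Olefination of F11 with F13 under the step 13 conditions would give (2S,3S)-4-[(1E)-3-{[(2R)-3-{3,4-bis[(triisopropylsilyl)oxy]phenyl}-1-methoxy-1-oxopropan-2-yl]oxy}-3-oxoprop-1-en-1-yl]-2-{3,4-bis[(triisopropylsilyl)oxy]phenyl}-7-[(triisopropylsilyl)oxy]-2,3-dihydro-1-benzofuran-3-carboxylic acid F14.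
   - Buffered fluoride (TBAF, AcOH, THF, 0 °C) would then release 19 without any Lewis acid.

**Further compounds**

F1 | step 7 | methyl 2-[3-(benzyloxy)-2-hydroxyphenyl]acetate | COC(=O)Cc1cccc(OCc2ccccc2)c1O
F2 | step 7 | methyl 2-[3-(benzyloxy)-2-{[3,4-bis(benzyloxy)phenyl]methoxy}phenyl]acetate | COC(=O)Cc1cccc(OCc2ccccc2)c1OCc1ccc(OCc2ccccc2)c(OCc2ccccc2)c1
F3 | step 7 | methyl 2-[3-(benzyloxy)-2-{[3,4-bis(benzyloxy)phenyl]methoxy}phenyl]-2-diazoacetate | COC(=O)C(=[N+]=[N-])c1cccc(OCc2ccccc2)c1OCc1ccc(OCc2ccccc2)c(OCc2ccccc2)c1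
F4 | step 7 | methyl (2S,3R)-7-(benzyloxy)-2-[3,4-bis(benzyloxy)phenyl]-2,3-dihydro-1-benzofuran-3-carboxylate | c1ccc(OCc3ccccc3)c2c1[C@@H](C(=O)OC)[C@@H](c1ccc(OCc3ccccc3)c(OCc3ccccc3)c1)O2
F5 | step 13 | (2S,3S)-7-(benzyloxy)-2-[3,4-bis(benzyloxy)phenyl]-4-[(1E)-3-tert-butoxy-3-oxoprop-1-en-1-yl]-2,3-dihydro-1-benzofuran-3-carboxylic acid | CC(C)(C)OC(=O)/C=C/c1ccc(OCc2ccccc2)c2c1[C@H](C(=O)O)[C@@H](c1ccc(OCc3ccccc3)c(OCc3ccccc3)c1)O2
F6 | step 13 | benzyl (2S,3S)-7-(benzyloxy)-2-[3,4-bis(benzyloxy)phenyl]-4-[(1E)-3-tert-butoxy-3-oxoprop-1-en-1-yl]-2,3-dihydro-1-benzofuran-3-carboxylate | CC(C)(C)OC(=O)/C=C/c1ccc(OCc2ccccc2)c2c1[C@H](C(=O)OCc1ccccc1)[C@@H](c1ccc(OCc3ccccc3)c(OCc3ccccc3)c1)O2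
F7 | step 13 | (2E)-3-[(2S,3S)-7-(benzyloxy)-3-[(benzyloxy)carbonyl]-2-[3,4-bis(benzyloxy)phenyl]-2,3-dihydro-1-benzofuran-4-yl]prop-2-enoic acid | OC(=O)/C=C/c1ccc(OCc2ccccc2)c2c1[C@H](C(=O)OCc1ccccc1)[C@@H](c1ccc(OCc3ccccc3)c(OCc3ccccc3)c1)O2
F8 | step 13 | benzyl (2S,3S)-7-(benzyloxy)-2-[3,4-bis(benzyloxy)phenyl]-4-[(1E)-3-{[(2R)-3-[3,4-bis(benzyloxy)phenyl]-1-methoxy-1-oxopropan-2-yl]oxy}-3-oxoprop-1-en-1-yl]-2,3-dihydro-1-benzofuran-3-carboxylate | COC(=O)[C@@H](Cc1ccc(OCc2ccccc2)c(OCc2ccccc2)c1)OC(=O)/C=C/c1ccc(OCc2ccccc2)c2c1[C@H](C(=O)OCc1ccccc1)[C@@H](c1ccc(OCc3ccccc3)c(OCc3ccccc3)c1)O2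
F9 | step 14 | (2S,3S)-2-(3,4-dihydroxyphenyl)-7-hydroxy-2,3-dihydro-1-benzofuran-3-carboxylic acid | c1ccc(O)c2c1[C@H](C(=O)O)[C@@H](c1ccc(O)c(O)c1)O2
F10 | step 14 | triisopropylsilyl (2S,3S)-2-{3,4-bis[(triisopropylsilyl)oxy]phenyl}-7-[(triisopropylsilyl)oxy]-2,3-dihydro-1-benzofuran-3-carboxylate | c1ccc(O[Si](C(C)C)(C(C)C)C(C)C)c2c1[C@H](C(=O)O[Si](C(C)C)(C(C)C)C(C)C)[C@@H](c1ccc(O[Si](C(C)C)(C(C)C)C(C)C)c(O[Si](C(C)C)(C(C)C)C(C)C)c1)O2
F11 | step 14 | (2S,3S)-2-{3,4-bis[(triisopropylsilyl)oxy]phenyl}-7-[(triisopropylsilyl)oxy]-2,3-dihydro-1-benzofuran-3-carboxylic acid | c1ccc(O[Si](C(C)C)(C(C)C)C(C)C)c2c1[C@H](C(=O)O)[C@@H](c1ccc(O[Si](C(C)C)(C(C)C)C(C)C)c(O[Si](C(C)C)(C(C)C)C(C)C)c1)O2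
F12 | step 14 | methyl (2R)-3-{3,4-bis[(triisopropylsilyl)oxy]phenyl}-2-hydroxypropanoate | COC(=O)[C@@H](Cc1ccc(O[Si](C(C)C)(C(C)C)C(C)C)c(O[Si](C(C)C)(C(C)C)C(C)C)c1)O
F13 | step 14 | methyl (2R)-2-(acryloyloxy)-3-{3,4-bis[(triisopropylsilyl)oxy]phenyl}propanoate | COC(=O)[C@@H](Cc1ccc(O[Si](C(C)C)(C(C)C)C(C)C)c(O[Si](C(C)C)(C(C)C)C(C)C)c1)OC(=O)C=C
F14 | step 14 | (2S,3S)-4-[(1E)-3-{[(2R)-3-{3,4-bis[(triisopropylsilyl)oxy]phenyl}-1-methoxy-1-oxopropan-2-yl]oxy}-3-oxoprop-1-en-1-yl]-2-{3,4-bis[(triisopropylsilyl)oxy]phenyl}-7-[(triisopropylsilyl)oxy]-2,3-dihydro-1-benzofuran-3-carboxylic acid | COC(=O)[C@@H](Cc1ccc(O[Si](C(C)C)(C(C)C)C(C)C)c(O[Si](C(C)C)(C(C)C)C(C)C)c1)OC(=O)/C=C/c1ccc(O[Si](C(C)C)(C(C)C)C(C)C)c2c1[C@H](C(=O)O)[C@@H](c1ccc(O[Si](C(C)C)(C(C)C)C(C)C)c(O[Si](C(C)C)(C(C)C)C(C)C)c1)O2
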